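## Retrosynthetic overview

1. The target comes from a protected briarane by late O-acylations, desilylation and allylic oxidation. Its ten-membered ring is closed last, at C4–C5, by an intramolecular B-alkyl Suzuki coupling of a Z-vinyl iodide with a terminal alkene.
2. The γ-lactone (C8 and C17) comes from a zinc Reformatsky closure of a C7 O-(2-bromopropanoyl) C8 ketone.
3. The C8–C9 bond comes from a late coupling of fragment A (ring A α-alkoxystannane, C1–C4, C9–C15, C20) with fragment B (Z-iodoalkenyl α-acyloxy aldehyde, C5–C8, C16–C19), followed by oxidation.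
4. Fragment A comes from a catalytic asymmetric Diels–Alder reaction of an amino-siloxy diene with (E)-4,4-dimethoxy-2-methylbut-2-enal. Fragment B comes from (S)-but-3-ene-1,2-diol and a Stork–Zhao iodo-olefination.
5. Ring order: ring A (Diels–Alder), then the γ-lactone (Reformatsky), then the ten-membered ring (Suzuki).

Convention: C-numbers are the briarane locants of the target (ring A = C1, C10–C14); α/β refer to ring A drawn with the C15 methyl β.

Assumption: where a chiral catalyst or reagent sets absolute configuration (steps 4, 5, 10, 11), the antipode named is the one expected from the usual selectivity models; if a sense proved opposite, the mirror-image catalyst would be used and nothing else changes.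

## Route

Step 1
Reactants: 1 butan-2-one
Product: 2 (E)-1-(dimethylamino)pent-1-en-3-one
Conditions: Me2NCH(OMe)2, neat, 100 °C, MeOH distilled off; fractional distillation
Reagents that add atoms: N,N-dimethylformamide dimethyl acetal, COC(OC)N(C)C
Why: Aminomethylenation (enaminone formation) takes place mainly at the less hindered methyl group and gives the E vinylogous amide, the minor methylene regioisomer being removed by distillation.

Step 2
Reactants: 2 (E)-1-(dimethylamino)pent-1-en-3-one
Product: 3 (1E,3Z)-3-(tert-butyldimethylsilyloxy)-N,N-dimethylpenta-1,3-dien-1-amine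
Conditions: KN(SiMe3)2, THF, −78 °C; t-BuMe2SiCl, −78 °C → rt
Reagents that add atoms: tert-butyldimethylsilyl chloride, CC(C)(C)[Si](C)(C)Cl
Why: Deprotonation of the ethyl group of the vinylogous amide and O-silylation of the Z-enolate (silyl enol ether formation) give the electron-rich 1-amino-3-siloxy diene with its methyl group on the outside.

Step 3
Reactants: 4 2,2-dimethoxyacetaldehyde; 5 propanal
Product: 6 (E)-4,4-dimethoxy-2-methylbut-2-enal
Conditions: pyrrolidine (10 mol %), PhCO2H (10 mol %), toluene, 60 °C, slow addition of 5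
Reagents that add atoms: none
Why: Amine-catalysed crossed aldol condensation works because only propanal can form the enamine and the acetal aldehyde is the better acceptor, and dehydration gives the thermodynamically preferred E enal.

Step 4
Reactants: 3 amino-siloxy diene; 6 (E)-4,4-dimethoxy-2-methylbut-2-enal
Product: 8 ring A enone aldehyde (1S,2S)-2-(dimethoxymethyl)-1,3-dimethyl-4-oxocyclohex-5-ene-1-carbaldehyde as C11 epimers, via cycloadduct 7 (not isolated)
Conditions: (R,R)-(salen)CrSbF6 [hexafluoroantimonate of the trivalent chromium complex of N,N'-bis(3,5-di-tert-butylsalicylidene)-1,2-cyclohexanediamine] (5 mol %), 4 Å MS, CH2Cl2, −40 °C; then HF·pyridine, MeCN, 0 °C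
Reagents that add atoms: none
Why: In this catalytic asymmetric Diels–Alder reaction the nucleophilic methyl-bearing diene terminus bonds to the enal β-carbon, suprafacial addition to the E dienophile places the C15 methyl cis to the C9 acetal (C1/C10), the chiral chromium Lewis acid selects the enal face, and fluoride-induced desilylation with β-elimination of dimethylamine unveils the enone.

Step 5
Reactants: 8 ring A enone aldehyde
Product: 9 (4S,5S)-5-(dimethoxymethyl)-4-[(1R)-1-hydroxyprop-2-en-1-yl]-4,6-dimethylcyclohex-2-en-1-one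
Conditions: Zn(CH=CH2)2 (2 equiv), (+)-MIB [(2R)-3-exo-morpholinoisoborneol] (10 mol %), toluene, −20 → 0 °C; NH4Cl aq
Reagents that add atoms: divinylzinc, C=C[Zn]C=C
Why: Amino-alcohol-catalysed organozinc addition touches only the aldehyde (not the enone) and the chiral zinc alkoxide delivers vinyl to the Re face, so the (2R) carbinol is set by the catalyst and not by the substrate's Felkin bias.

Step 6
Reactants: 9 (2R)-allylic alcohol
Product: 10 (4S,5R,6S)-5-(dimethoxymethyl)-6-hydroxy-4-[(1R)-1-hydroxyprop-2-en-1-yl]-4,6-dimethylcyclohex-2-en-1-one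
Conditions: LiN(SiMe3)2 (2.3 equiv), THF, −78 °C; then 3-phenyl-2-(phenylsulfonyl)oxaziridine, −78 °C; NH4Cl aq
Reagents that add atoms: 3-phenyl-2-(phenylsulfonyl)oxaziridine (Davis reagent), O=S(=O)(c1ccccc1)N1OC1c1ccccc1
Why: In this enolate oxidation only the C11 α'-proton can be removed (C1 is quaternary), which erases the C11 mixture, and the oxaziridine attacks the cross-conjugated dienolate anti to the β-oriented C10 acetal branch and the β C15 methyl, so the new hydroxyl is α.

Step 7
Reactants: 10 11α-hydroxy enone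
Product: 11 ring A triol (11α-OH and 12β-OH)
Conditions: NaBH4, CeCl3·7H2O, MeOH, −78 → −40 °C
Reagents that add atoms: none
Why: Luche reduction gives clean 1,2-reduction of the enone, hydride arriving anti to the C11 methyl to give mainly the 12β-alcohol, whose configuration is without consequence because C12 returns to a ketone in step 27.

Step 8
Reactants: 11 ring A triol
Product: 13 tris-TES aldehyde (C9 formyl on C10), via tris-TES acetal 12 (not isolated)
Conditions: Et3SiOTf (5 equiv), 2,6-lutidine (8 equiv), CH2Cl2, −78 → 0 °C; then H2O, rt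
Reagents that add atoms: triethylsilyl trifluoromethanesulfonate, CC[Si](CC)(CC)OS(=O)(=O)C(F)(F)F; water, O
Why: The silyl triflate silylates all three hydroxyls and then, with lutidine, turns the dimethyl acetal into a pyridinium-type N,O-acetal salt that water hydrolyses to the aldehyde (silyl triflate/pyridine-base acetal cleavage) under non-basic conditions that leave the silyl ethers and C10 untouched.

Step 9
Reactants: 13 tris-TES aldehyde
Product: 15 acylstannane (C10–C(=O)SnBu3), via lithium stannylalkoxide 14 (not isolated)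
Conditions: Bu3SnLi (1.3 equiv), THF, −78 °C; then 1,1'-(azodicarbonyl)dipiperidine, −78 → 0 °C
Reagents that add atoms: tributylstannyllithium, [Li][Sn](CCCC)(CCCC)CCCC
Why: Nucleophilic stannylation of the aldehyde followed by hydride-transfer oxidation of the alkoxide by the azodicarboxamide (Mukaiyama-type oxidation) gives the acylstannane and removes the uncontrolled C9 centre.

Step 10
Reactants: 15 acylstannane
Product: 17 fragment A (9S)-α-(methoxymethoxy)stannane, via hydroxystannane 16 (not isolated)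
Conditions: (R)-BINAL-H [LiAlH(OEt)((R)-1,1'-binaphthalene-2,2'-diolate)], THF, −78 °C; then MeOCH2Cl, i-Pr2NEt, CH2Cl2, 0 °C
Reagents that add atoms: chloromethyl methyl ether, COCCl
Why: Reagent-controlled BINAL-H reduction of the acylstannane sets the (9S) α-hydroxystannane, which is trapped at once as the MOM ether (Williamson-type acetalisation) because free α-hydroxystannanes revert to the aldehyde.

Step 11
Reactants: 18 rac-2-vinyloxirane
Product: 19 (S)-but-3-ene-1,2-diol
Conditions: H2O (0.45 equiv), (R,R)-(salen)Co(OAc) [acetate of the trivalent cobalt complex of N,N'-bis(3,5-di-tert-butylsalicylidene)-1,2-cyclohexanediamine] (0.5 mol %), THF, 0 °C → rt; unreacted (R)-epoxide distilled off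
Reagents that add atoms: water, O
Why: In this hydrolytic kinetic resolution one epoxide enantiomer is opened by water at the terminal carbon, so the stereocentre is untouched and the diol is obtained in high ee when water is limiting.

Step 12
Reactants: 19 (S)-but-3-ene-1,2-diol
Product: 20 (S)-2,2-dimethyl-4-vinyl-1,3-dioxolane
Conditions: Me2C(OMe)2, p-TsOH (cat.), CH2Cl2, rt
Reagents that add atoms: 2,2-dimethoxypropane, COC(C)(C)OC
Why: Acid-catalysed transketalisation protects the 1,2-diol as the acetonide without touching the stereocentre.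

Step 13
Reactants: 20 (S)-2,2-dimethyl-4-vinyl-1,3-dioxolane
Product: 21 (R)-2,2-dimethyl-1,3-dioxolane-4-carbaldehyde
Conditions: O3, CH2Cl2, −78 °C; then PPh3, −78 °C → rt; used at once
Reagents that add atoms: ozone, [O-][O+]=O
Why: Ozonolysis with reductive work-up cleaves the only alkene to the aldehyde under neutral conditions that do not epimerise the α-alkoxy centre.

Step 14
Reactants: 21 (R)-2,2-dimethyl-1,3-dioxolane-4-carbaldehyde
Product: 22 (S)-4-[(Z)-2-iodoprop-1-en-1-yl]-2,2-dimethyl-1,3-dioxolane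
Conditions: [Ph3PCH(I)CH3]I, NaN(SiMe3)2, THF/DMPU, −78 → −20 °C
Reagents that add atoms: (1-iodoethyl)triphenylphosphonium iodide, CC(I)[P+](c1ccccc1)(c1ccccc1)c1ccccc1.[I-]
Why: The Stork–Zhao Wittig olefination with the non-stabilised α-iodo ylide gives the Z trisubstituted vinyl iodide (iodine cis to C7) under kinetic control at low temperature, where the α-alkoxy aldehyde is not epimerised.

Step 15
Reactants: 22 iodoalkenyl acetonide
Product: 23 (S,Z)-4-iodopent-3-ene-1,2-diol
Conditions: AcOH/H2O (4:1), 40 °C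
Reagents that add atoms: none
Why: Mild acidic acetal hydrolysis frees the diol and leaves the vinyl iodide and its geometry intact.

Step 16
Reactants: 23 (S,Z)-4-iodopent-3-ene-1,2-diol
Product: 24 (S,Z)-4-iodo-1-(triethylsilyloxy)pent-3-en-2-ol
Conditions: Et3SiCl (1.05 equiv), imidazole, CH2Cl2, −20 °C
Reagents that add atoms: triethylsilyl chloride, CC[Si](CC)(CC)Cl
Why: Selective silylation works because the primary hydroxyl reacts much faster than the secondary allylic one at low temperature.

Step 17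
Reactants: 24 primary TES ether
Product: 25 (S,Z)-4-iodo-1-(triethylsilyloxy)pent-3-en-2-yl 2-bromopropanoate
Conditions: (±)-CH3CHBrCOBr, pyridine, CH2Cl2, −20 → 0 °C
Reagents that add atoms: 2-bromopropanoyl bromide, CC(Br)C(Br)=O
Why: Acylation of the C7 hydroxyl installs C17–C19 as the Reformatsky donor, the CHBr epimers being irrelevant because that centre becomes an enolate.

Step 18
Reactants: 25 bromopropanoate TES ether
Product: 26 (S,Z)-1-hydroxy-4-iodopent-3-en-2-yl 2-bromopropanoate
Conditions: HF·pyridine, pyridine, THF, 0 °C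
Reagents that add atoms: none
Why: Fluoride desilylation under mildly acidic conditions frees the primary alcohol without 1,2-acyl migration.

Step 19
Reactants: 26 primary alcohol
Product: 27 fragment B (S,Z)-4-iodo-1-oxopent-3-en-2-yl 2-bromopropanoate
Conditions: Dess–Martin periodinane, NaHCO3, CH2Cl2, 0 °C; used at once
Reagents that add atoms: none
Why: Dess–Martin oxidation is neutral, so the α-acyloxy β,γ-unsaturated aldehyde is formed without epimerisation at C7 or migration of the double bond.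

Step 20
Reactants: 17 fragment A stannane (1.2 equiv); 27 fragment B aldehyde
Product: 30 coupled carbinol (C8 epimers), via organolithium 28 (not isolated), via organocerium 29 (not isolated)
Conditions: n-BuLi, THF, −78 °C, 10 min; CeCl3, THF, −78 °C; then 27, −78 °C; AcOH, −78 °C
Reagents that add atoms: none
Why: Tin–lithium exchange of the α-alkoxystannane proceeds with retention and gives a configurationally stable α-alkoxyalkyllithium, and its transmetalation to the non-basic organocerium allows clean 1,2-addition to the aldehyde without iodine–metal exchange or ester attack, so C8–C9 is formed with C9 fixed while the new C8 carbinol mixture converges on oxidation.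

Step 21
Reactants: 30 coupled carbinol
Product: 31 α-acyloxy ketone (C8 ketone)
Conditions: Dess–Martin periodinane, pyridine, CH2Cl2, 0 °C → rt
Reagents that add atoms: none
Why: Dess–Martin oxidation converts both C8 epimers into one ketone under buffered conditions that spare the acidic C7 and C9 α-centres.

Step 22
Reactants: 31 α-acyloxy ketone
Product: 33 γ-lactone with 8-OH, via zinc enolate 32 (not isolated)
Conditions: Zn dust (activated with Me3SiCl), THF, 0 °C → rt; NH4Cl aq
Reagents that add atoms: none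
Why: In this intramolecular Reformatsky reaction zinc inserts into the C–Br bond and the enolate closes the five-membered lactone onto the ketone; the C7–O tether keeps the C9 branch away from the C6 alkenyl group, and zinc chelation of the ketone with the C9 MOM ether exposes the same face, so 8-OH ends cis to C6 and the C17 methyl settles anti to the C9 branch.

Step 23
Reactants: 33 γ-lactone
Product: 35 protected briarane macrocycle, via alkylborane 34 (not isolated)
Conditions: 9-BBN-H (3 equiv), THF, 0 °C → rt; then slow addition to Pd(dppf)Cl2 (20 mol %), AsPh3, Cs2CO3, DMF/THF/H2O, 0.002 M, 50 °C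
Reagents that add atoms: none
Why: 9-BBN hydroborates only the monosubstituted terminal alkene, and the intramolecular B-alkyl Suzuki–Miyaura coupling with the vinyl iodide forms C4–C5 with retention of the Z geometry under high dilution, creating no stereocentre.

Step 24
Reactants: 35 protected macrocycle
Product: 36 9-alcohol
Conditions: Me2BBr, CH2Cl2, −78 °C; then NaHCO3 aq
Reagents that add atoms: none
Why: Bromodimethylborane cleaves the acetal-type MOM ether at −78 °C (Lewis-acid acetal cleavage) while the silyl ethers and the lactone survive.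

Step 25
Reactants: 36 9-alcohol
Product: 37 9-acetate
Conditions: Ac2O, DMAP, pyridine, CH2Cl2, rt
Reagents that add atoms: acetic anhydride, CC(=O)OC(C)=O
Why: DMAP-catalysed acylation esterifies the only free secondary hydroxyl, the tertiary C8 hydroxyl being unreactive under these conditions.

Step 26
Reactants: 37 9-acetate
Product: 38 9-O-acetyl 2,8,11,12-tetraol
Conditions: HF·pyridine, THF, 0 °C → rt
Reagents that add atoms: none
Why: Fluoride desilylation removes the three triethylsilyl ethers under conditions that leave the acetate and the lactone alone.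

Step 27
Reactants: 38 tetraol
Product: 39 2-hydroxy enone (C12 ketone)
Conditions: MnO2 (activated, 20 equiv), CH2Cl2, rt
Reagents that add atoms: none
Why: Manganese dioxide oxidises only the allylic C12 alcohol, so the enone returns while the saturated C2 alcohol and the tertiary alcohols stay.

Step 28
Reactants: 39 2-hydroxy enone
Product: 40 target CNP0346936.2
Conditions: n-PrCOCl, pyridine, DMAP (cat.), CH2Cl2, 0 °C
Reagents that add atoms: butanoyl chloride, CCCC(Cl)=O
Why: Acylation takes the only secondary hydroxyl (C2), the tertiary C8 and C11 hydroxyls being too hindered, which completes the target.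

## Compound list

1 | butan-2-one | CCC(C)=O | starting material
2 | (E)-1-(dimethylamino)pent-1-en-3-one | CCC(=O)/C=C/N(C)C | intermediate
3 | (1E,3Z)-3-(tert-butyldimethylsilyloxy)-N,N-dimethylpenta-1,3-dien-1-amine | C/C=C(O[Si](C)(C)C(C)(C)C)/C=C/N(C)C | intermediate
4 | 2,2-dimethoxyacetaldehyde | COC(OC)C=O | starting material
5 | propanal | CCC=O | starting material
6 | (E)-4,4-dimethoxy-2-methylbut-2-enal | O=C/C(C)=C/C(OC)OC | intermediate
7 | endo cycloadduct, not isolated: 4-(tert-butyldimethylsilyloxy)-2-(dimethoxymethyl)-6-(dimethylamino)-1,3-dimethylcyclohex-4-ene-1-carbaldehyde (C1: CH3 β, CHO α; C10: CH(OMe)2 β; C11: CH3 α; C14: NMe2 α) | O=C[C@@]1(C)[C@@H](N(C)C)C=C(O[Si](C)(C)C(C)(C)C)[C@@H](C)[C@@H]1C(OC)OC | intermediate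
8 | ring A enone aldehyde, (1S,2S)-2-(dimethoxymethyl)-1,3-dimethyl-4-oxocyclohex-5-ene-1-carbaldehyde (C1: CH3 β, CHO α; C10: CH(OMe)2 β; C11 epimers, both converge in step 6) | O=C[C@@]1(C)C=CC(=O)C(C)[C@@H]1C(OC)OC | intermediate
9 | (4S,5S)-5-(dimethoxymethyl)-4-[(1R)-1-hydroxyprop-2-en-1-yl]-4,6-dimethylcyclohex-2-en-1-one (C2 is R; C11 epimers) | C=C[C@@H](O)[C@@]1(C)C=CC(=O)C(C)[C@@H]1C(OC)OC | intermediate
10 | (4S,5R,6S)-5-(dimethoxymethyl)-6-hydroxy-4-[(1R)-1-hydroxyprop-2-en-1-yl]-4,6-dimethylcyclohex-2-en-1-one (C11: OH α, CH3 β) | C=C[C@@H](O)[C@@]1(C)C=CC(=O)[C@@](C)(O)[C@@H]1C(OC)OC | intermediate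
11 | ring A triol: 12β-allylic alcohol of 10 (C2 OH; C11 OH α; C12 OH β, expected major epimer; C13=C14; C10 CH(OMe)2 β) | C=C[C@@H](O)[C@@]1(C)C=C[C@H](O)[C@@](C)(O)[C@@H]1C(OC)OC | intermediate
12 | 2,11,12-tris-O-triethylsilyl ether of 11 with the dimethyl acetal intact, not isolated | C=C[C@@H](O[Si](CC)(CC)CC)[C@@]1(C)C=C[C@H](O[Si](CC)(CC)CC)[C@@](C)(O[Si](CC)(CC)CC)[C@@H]1C(OC)OC | intermediate
13 | tris-TES aldehyde: C9 formyl group on C10 (β), O-triethylsilyl at C2, C11 and C12 | C=C[C@@H](O[Si](CC)(CC)CC)[C@@]1(C)C=C[C@H](O[Si](CC)(CC)CC)[C@@](C)(O[Si](CC)(CC)CC)[C@@H]1C=O | intermediate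
14 | lithium alkoxide of the C9 α-hydroxy tributylstannane (C9 epimers), not isolated | C=C[C@@H](O[Si](CC)(CC)CC)[C@@]1(C)C=C[C@H](O[Si](CC)(CC)CC)[C@@](C)(O[Si](CC)(CC)CC)[C@@H]1C(O[Li])[Sn](CCCC)(CCCC)CCCC | intermediate
15 | acylstannane: C10–C(=O)SnBu3, otherwise as 13 | C=C[C@@H](O[Si](CC)(CC)CC)[C@@]1(C)C=C[C@H](O[Si](CC)(CC)CC)[C@@](C)(O[Si](CC)(CC)CC)[C@@H]1C(=O)[Sn](CCCC)(CCCC)CCCC | intermediate
16 | (9S)-α-hydroxystannane, not isolated | C=C[C@@H](O[Si](CC)(CC)CC)[C@@]1(C)C=C[C@H](O[Si](CC)(CC)CC)[C@@](C)(O[Si](CC)(CC)CC)[C@@H]1[C@@H](O)[Sn](CCCC)(CCCC)CCCC | intermediate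
17 | fragment A: (9S)-(methoxymethoxy)(tributylstannyl)methyl group on C10 (β); ring A with C11 OTES α, C12 OTES β, C13=C14; (2R)-1-(triethylsilyloxy)allyl on C1 (α) | C=C[C@@H](O[Si](CC)(CC)CC)[C@@]1(C)C=C[C@H](O[Si](CC)(CC)CC)[C@@](C)(O[Si](CC)(CC)CC)[C@@H]1[C@@H](OCOC)[Sn](CCCC)(CCCC)CCCC | intermediate
18 | rac-2-vinyloxirane | C=CC1CO1 | starting material
19 | (S)-but-3-ene-1,2-diol | C=C[C@H](O)CO | intermediate
20 | (S)-2,2-dimethyl-4-vinyl-1,3-dioxolane | C=C[C@H]1COC(C)(C)O1 | intermediate
21 | (R)-2,2-dimethyl-1,3-dioxolane-4-carbaldehyde | O=C[C@H]1COC(C)(C)O1 | intermediate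
22 | (S)-4-[(Z)-2-iodoprop-1-en-1-yl]-2,2-dimethyl-1,3-dioxolane | I/C(C)=C\[C@H]1COC(C)(C)O1 | intermediate
23 | (S,Z)-4-iodopent-3-ene-1,2-diol | I/C(C)=C\[C@H](O)CO | intermediate
24 | (S,Z)-4-iodo-1-(triethylsilyloxy)pent-3-en-2-ol | I/C(C)=C\[C@H](O)CO[Si](CC)(CC)CC | intermediate
25 | (S,Z)-4-iodo-1-(triethylsilyloxy)pent-3-en-2-yl 2-bromopropanoate (epimers at CHBr) | I/C(C)=C\[C@H](OC(=O)C(C)Br)CO[Si](CC)(CC)CC | intermediate
26 | (S,Z)-1-hydroxy-4-iodopent-3-en-2-yl 2-bromopropanoate (epimers at CHBr) | I/C(C)=C\[C@H](OC(=O)C(C)Br)CO | intermediate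
27 | fragment B: (S,Z)-4-iodo-1-oxopent-3-en-2-yl 2-bromopropanoate (epimers at CHBr) | I/C(C)=C\[C@H](OC(=O)C(C)Br)C=O | intermediate
28 | α-(methoxymethoxy)alkyllithium from 17 (Li in place of SnBu3, retention), not isolated | C=C[C@@H](O[Si](CC)(CC)CC)[C@@]1(C)C=C[C@H](O[Si](CC)(CC)CC)[C@@](C)(O[Si](CC)(CC)CC)[C@@H]1[C@@H](OCOC)[Li] | intermediate
29 | dichlorocerium reagent (CeCl2 in place of Li, retention), not isolated | C=C[C@@H](O[Si](CC)(CC)CC)[C@@]1(C)C=C[C@H](O[Si](CC)(CC)CC)[C@@](C)(O[Si](CC)(CC)CC)[C@@H]1[C@@H](OCOC)[Ce](Cl)Cl | intermediate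
30 | coupled carbinol: C9 (R, OMOM)–C8H(OH)–C7 (S, O-2-bromopropanoyl)–C6H=C5(CH3)I (Z); C8 and CHBr epimers | C=C[C@@H](O[Si](CC)(CC)CC)[C@@]1(C)C=C[C@H](O[Si](CC)(CC)CC)[C@@](C)(O[Si](CC)(CC)CC)[C@@H]1[C@@H](OCOC)C(O)[C@@H](OC(=O)C(C)Br)/C=C(C)\I | intermediate
31 | α-acyloxy ketone: C8 ketone of 30 (CHBr epimers) | C=C[C@@H](O[Si](CC)(CC)CC)[C@@]1(C)C=C[C@H](O[Si](CC)(CC)CC)[C@@](C)(O[Si](CC)(CC)CC)[C@@H]1[C@@H](OCOC)C(=O)[C@@H](OC(=O)C(C)Br)/C=C(C)\I | intermediate
32 | bromozinc enolate of the propanoate (drawn C-bound), not isolated | C=C[C@@H](O[Si](CC)(CC)CC)[C@@]1(C)C=C[C@H](O[Si](CC)(CC)CC)[C@@](C)(O[Si](CC)(CC)CC)[C@@H]1[C@@H](OCOC)C(=O)[C@@H](OC(=O)C(C)[Zn]Br)/C=C(C)\I | intermediate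
33 | γ-lactone C7–O–C19(=O)–C17H(CH3)–C8(OH): (7S,17R), 8-OH and 17-CH3 cis to the C6 alkenyl group and trans to the C9 branch; (Z)-2-iodopropenyl on C7 | C=C[C@@H](O[Si](CC)(CC)CC)[C@@]1(C)C=C[C@H](O[Si](CC)(CC)CC)[C@@](C)(O[Si](CC)(CC)CC)[C@@H]1[C@@H](OCOC)[C@]2(O)[C@@H](C)C(=O)O[C@H]2/C=C(C)\I | intermediate
34 | B-alkyl-9-borabicyclo[3.3.1]nonane at C4, not isolated | C1CC2CCCC(C1)B2CC[C@@H](O[Si](CC)(CC)CC)[C@@]3(C)C=C[C@H](O[Si](CC)(CC)CC)[C@@](C)(O[Si](CC)(CC)CC)[C@@H]3[C@@H](OCOC)[C@]4(O)[C@@H](C)C(=O)O[C@H]4/C=C(C)\I | intermediate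
35 | protected briarane macrocycle: 2-O-TES, 9-O-MOM, 11,12-di-O-TES, 8-OH, 5Z, 13-ene | CC[Si](CC)(CC)O[C@@H]1CC/C(C)=C\[C@@H]2OC(=O)[C@H](C)[C@@]2(O)[C@H](OCOC)[C@@H]2[C@]1(C)C=C[C@H](O[Si](CC)(CC)CC)[C@@]2(C)O[Si](CC)(CC)CC | intermediate
36 | 9-alcohol of 35 | CC[Si](CC)(CC)O[C@@H]1CC/C(C)=C\[C@@H]2OC(=O)[C@H](C)[C@@]2(O)[C@H](O)[C@@H]2[C@]1(C)C=C[C@H](O[Si](CC)(CC)CC)[C@@]2(C)O[Si](CC)(CC)CC | intermediate
37 | 9-acetate of 36 | CC[Si](CC)(CC)O[C@@H]1CC/C(C)=C\[C@@H]2OC(=O)[C@H](C)[C@@]2(O)[C@H](OC(C)=O)[C@@H]2[C@]1(C)C=C[C@H](O[Si](CC)(CC)CC)[C@@]2(C)O[Si](CC)(CC)CC | intermediate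
38 | 9-O-acetyl 2,8,11,12-tetraol | O[C@@H]1CC/C(C)=C\[C@@H]2OC(=O)[C@H](C)[C@@]2(O)[C@H](OC(C)=O)[C@@H]2[C@]1(C)C=C[C@H](O)[C@@]2(C)O | intermediate
39 | 2-hydroxy enone (target lacking the butanoyl group) | O[C@@H]1CC/C(C)=C\[C@@H]2OC(=O)[C@H](C)[C@@]2(O)[C@H](OC(C)=O)[C@@H]2[C@]1(C)C=CC(=O)[C@@]2(C)O | intermediate
40 | CNP0346936.2 | CCCC(=O)O[C@@H]1CC/C(C)=C\[C@@H]2OC(=O)[C@H](C)[C@@]2(O)[C@H](OC(C)=O)[C@@H]2[C@]1(C)C=CC(=O)[C@@]2(C)O | target

## Step count and risks

Total step count: 28. Longest linear sequence: 18 steps (steps 1, 2, 4–10, 20–28; the fragment B line, steps 11–19 then 20–28, is equally long).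

Steps most likely to fail:

Step 23 (ten-membered ring by B-alkyl Suzuki coupling; ring strain, possible ionisation of the allylic lactone by palladium). Fallback: C4 is made an electrophile and the ring is closed without boron or base by a nickel-catalysed reductive cross-electrophile coupling. Setting out from 33, hydroboration–oxidation (9-BBN-H; NaBO3) gives primary alcohol F9. I2/PPh3/imidazole converts it into primary iodide F10. Slow addition of F10 to NiBr2·glyme, 4,4'-di-tert-butyl-2,2'-bipyridine and Mn powder in DMA joins the alkyl iodide to the vinyl iodide and comes back to the route at 35.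

Step 20 (organocerium addition in the presence of the α-bromo ester; acyl shift or ester attack). Fallback: the bromo ester is put on only after the coupling. Setting out from 23, 4-methoxybenzaldehyde dimethyl acetal/PPTS gives 4-methoxybenzylidene acetal F3. i-Bu2AlH opens it to the primary alcohol with the PMB ether on C7, F4, and Dess–Martin oxidation gives aldehyde F5. The organocerium made from 17 as in step 20 adds to it to give coupled carbinol F6, Dess–Martin oxidation gives ketone F7, and DDQ removes the PMB group to give α-hydroxy ketone F8. Acylation with 2-bromopropanoyl bromide and pyridine comes back to the route at 31.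

Step 4 (rate and enantioselectivity of the chromium–salen Diels–Alder reaction with a trisubstituted enal and a terminally substituted diene). Fallback: a simpler 2-siloxy diene under chiral Brønsted-acid-activated boron catalysis, with a separate dehydrogenation. Setting out from 6, commercial pent-1-en-3-one with t-BuMe2SiOTf/Et3N gives (Z)-3-(tert-butyldimethylsilyloxy)penta-1,3-diene F1. It adds to 6 under the triflimide-activated (R)-o-tolyl oxazaborolidine to give silyl enol ether adduct F2. Saegusa–Ito oxidation with palladium diacetate in MeCN comes back to the route at 8.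

## Further compounds

F1 | step 4 | (Z)-3-(tert-butyldimethylsilyloxy)penta-1,3-diene | C=C/C(O[Si](C)(C)C(C)(C)C)=C/C
F2 | step 4 | silyl enol ether adduct: 4-(tert-butyldimethylsilyloxy)-2-(dimethoxymethyl)-1,3-dimethylcyclohex-4-ene-1-carbaldehyde (C1: CH3 β, CHO α; C10: CH(OMe)2 β; C11: CH3 β) | O=C[C@@]1(C)CC=C(O[Si](C)(C)C(C)(C)C)[C@H](C)[C@@H]1C(OC)OC
F3 | step 20 | (4S)-4-[(Z)-2-iodoprop-1-en-1-yl]-2-(4-methoxyphenyl)-1,3-dioxolane (acetal epimers) | COc1ccc(cc1)C1OC[C@@H](O1)/C=C(C)\I
F4 | step 20 | (S,Z)-4-iodo-2-(4-methoxybenzyloxy)pent-3-en-1-ol | OC[C@@H](OCc1ccc(OC)cc1)/C=C(C)\I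
F5 | step 20 | (S,Z)-4-iodo-2-(4-methoxybenzyloxy)pent-3-enal | O=C[C@@H](OCc1ccc(OC)cc1)/C=C(C)\I
F6 | step 20 | coupled carbinol with C7 O-PMB (C8 epimers) | C=C[C@@H](O[Si](CC)(CC)CC)[C@@]1(C)C=C[C@H](O[Si](CC)(CC)CC)[C@@](C)(O[Si](CC)(CC)CC)[C@@H]1[C@@H](OCOC)C(O)[C@@H](OCc1ccc(OC)cc1)/C=C(C)\I
F7 | step 20 | C8 ketone with C7 O-PMB | C=C[C@@H](O[Si](CC)(CC)CC)[C@@]1(C)C=C[C@H](O[Si](CC)(CC)CC)[C@@](C)(O[Si](CC)(CC)CC)[C@@H]1[C@@H](OCOC)C(=O)[C@@H](OCc1ccc(OC)cc1)/C=C(C)\I
F8 | step 20 | C7 α-hydroxy C8 ketone | C=C[C@@H](O[Si](CC)(CC)CC)[C@@]1(C)C=C[C@H](O[Si](CC)(CC)CC)[C@@](C)(O[Si](CC)(CC)CC)[C@@H]1[C@@H](OCOC)C(=O)[C@@H](O)/C=C(C)\I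
F9 | step 23 | C4 primary alcohol of lactone 33 | OCC[C@@H](O[Si](CC)(CC)CC)[C@@]1(C)C=C[C@H](O[Si](CC)(CC)CC)[C@@](C)(O[Si](CC)(CC)CC)[C@@H]1[C@@H](OCOC)[C@]2(O)[C@@H](C)C(=O)O[C@H]2/C=C(C)\I
F10 | step 23 | C4 primary iodide of lactone 33 | ICC[C@@H](O[Si](CC)(CC)CC)[C@@]1(C)C=C[C@H](O[Si](CC)(CC)CC)[C@@](C)(O[Si](CC)(CC)CC)[C@@H]1[C@@H](OCOC)[C@]2(O)[C@@H](C)C(=O)O[C@H]2/C=C(C)\I
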